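## The problem

Compound 7 is a hydroazulene: a cyclopentane (C1–C5) fused through the C1–C5 bond to a cycloheptane (C1, C10, C9, C8, C7, C6, C5). In the daucane numbering used throughout, C1 carries the angular methyl (C15), C4 the isopropyl group (C11–C13), C5 the ring-fusion hydroxyl, C8 a methyl (C14) and a hydroxyl, C9 the 4-methoxybenzoyloxy group, and C10 is the methylene between C9 and C1. There are five stereocentres, (1R,4R,5S,8R,9R). C1 (quaternary), C4 and C5 (fully substituted) are contiguous and carry methyl, isopropyl and hydroxyl on one face of the cyclopentane, so the ring fusion is cis. C8 and C9 form a trans-diol monoester: the C9 oxygen lies on the face of the C5 hydroxyl, the C8 hydroxyl on the other. C1, C4 and C5 have no neighbour that could control them and must be set together, whereas C8 and C9 can be derived from C5, whose hydroxyl sits directly across the seven-membered ring from C8–C9. The fragile points are the two tertiary alcohols (ionisation and dehydration in strong acid), the readiness of the C5 hydroxyl to bridge to C8 or C9 when an electrophilic centre is offered on the opposite face, and the aryl ester, which is best introduced last. A short synthesis is possible because the fifteen skeletal carbons, read C10–C9–C8(C14)–C7–C6–C5–C1(C15)–C2–C3–C4–C11(C12,C13), are an unrearranged head-to-tail farnesane chain: only the ring bonds C1–C10 and C4–C5 are missing, C8–C9 is where the first alkene of such a chain lies, and the C5 hydroxyl stands where the charge of a cyclisation would come to rest.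

## Retrosynthesis

**Ester C–O bond at C9.** Cutting it leads from 7 to triol 5 and acid chloride 6. This is preferred to carrying the aroyl group through earlier steps, because the ester tolerates neither the acid of the cyclisation nor basic epoxide openings. In 5 the C9 hydroxyl is the only secondary one, so no protecting group is needed. The precursor loses the arene and all base sensitivity. The forward step only has to tell one secondary hydroxyl from two tertiary ones.

**C8–O bond.** Cutting it in 5 gives epoxide 4, whose oxygen bridges C8 and C9 on the face of the C5 hydroxyl. A trans-diol calls for anti opening of an epoxide; cis-dihydroxylation would give the wrong relative configuration, and the epoxide on the other face would need basic opening at C9 with the C5 hydroxyl protected. The precursor has one oxygen less. The forward step must bring the nucleophile to the tertiary carbon C8 with inversion, without participation of the C5 hydroxyl.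

**Epoxide oxygen.** Removing it gives alkene 3, which has three stereocentres, one hydroxyl and one alkene. An undirected oxidant could attack either face, and the epoxide anti to the C5 hydroxyl is set up for transannular etherification; direction by that hydroxyl avoids both. The forward step must deliver oxygen to the face of C8=C9 on which the C5 hydroxyl stands.

**Ring bonds C1–C10 and C4–C5, with the C5–O bond (key disconnection).** Cutting these together unravels 3 to the achiral open-chain acetate 2, which has no ring and no stereocentre. Cutting only one ring bond, as the roads not taken do, leaves a monocyclic compound that still needs carbon–carbon bonds and functional-group removal; cutting both uses the fact that all fifteen carbons and the C8=C9 alkene are already in place in 2. The forward reaction must ionise at C10, close the seven-membered ring at C1, close the five-membered ring between C5 and C4, move the charge from C11 through C4 to C5 by two hydride shifts and hydrate C5, all in one enantiotopic fold.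

**Acetate C–O bond.** Cutting it gives alcohol 1, which is commercial. The acetate is preferred to the free alcohol as the ionising group because the hydroxyl source for the last event of the cascade can then be dosed independently of the substrate; it is preferred to a halide because it can be stored and purified. The forward step is a plain O-acetylation that leaves the 2Z geometry untouched.

## Roads not taken

**Alternative 1:** The cut is the C1–C5 bond of the cyclopentane, made together with the C4=C5 double bond from a ketone and one added carbon; the seven-membered ring is left for later. (S)-Citronellol A1 would be silylated, hydroborated and oxidised to the isopropyl ketone A2, whose carbonyl carbon is C4. A lithiated silyldiazomethane reagent converts the carbonyl into an alkylidene carbene with the new carbon C5 at its tip, and this inserts into the tertiary C1–H bond with retention to give cyclopentene A3.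
- Merits: the insertion is a known reaction of known scope, and the quaternary centre C1 is taken from the chiral pool with full fidelity.
- Weak points for 7: A3 holds eleven of the fifteen carbons and one of five stereocentres. C4=C5 must still become C4–H and a C5 carbinol bearing C6, with hydroxyl cis to isopropyl; C6, C7, C8 and C14 must be added; the seven-membered ring must be closed onto C9; only then can C8 and C9 be addressed.
- Comparison: in certainty this road is ahead, since the absolute configuration is bought with A1 and not created by a catalyst. The chosen plan sets step economy against it: step 2 gives the whole bicycle with three stereocentres from an achiral chain, and 7 follows in three further steps.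

**Alternative 2:** The cut is C1–C10 alone, made by a 1,2-shift and not by cation–olefin addition. Epoxy alcohol A4 is a 4-methylcyclohex-3-enol whose carbinol carbon C5 bears a trisubstituted oxirane (C1–C2). With a boron Lewis acid the oxirane opens at the tertiary carbon C1, ring carbon C10 migrates from C5 to C1 anti to the departing oxygen, and C5 becomes a carbonyl, giving cycloheptenone A5.
- Merits: the rearrangement type is well precedented and stereospecific, so C1 follows from an enantioselective epoxidation. A5 already has the C8=C9 alkene and a C5 carbonyl next to the quaternary centre.
- Weak points for 7: C10 must migrate in preference to C6, and the two differ only in being allylic and homoallylic. A5 carries a C2 hydroxyl that the target lacks. C4 with its isopropyl group (four carbons) must still be attached and joined to C5 with hydroxyl cis to isopropyl. A4 itself needs several steps.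
- Comparison: for the bond C1–C10 taken alone this road is better founded than step 2. The chosen plan sets against it that the same bond, the C4–C5 bond and the C4 and C5 stereocentres arrive together with no oxygen to delete; its fallback for step 2 borrows the ring-expansion idea in sigmatropic form.

**Alternative 3:** The cut goes through C5–C6 and C7–C8, two bonds of the seven-membered ring, with an oxygen atom bridging C5 and C8. The oxidopyrylium ylide A6 (ring O, C8, C9, C10, C1, C5, fused to a cyclopentane that already carries C4) would be generated in situ and add across the alkynyl sulfone A7 in a (5+2) cycloaddition. The product is the bridged adduct A8 with a C9 ketone, a C1=C10 alkene and a sulfone on C6.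
- Merits: the cycloaddition is well known; it builds the seven-membered ring and places oxygen on C5, C8 and C9 at once; the isopropyl group should send the alkyne to the opposite face, so the bridging oxygen is cis to isopropyl at C5 as 7 requires.
- Weak points for 7: the bridge holds the C8 oxygen on the same face as the C5 oxygen, whereas in 7 they lie on opposite faces, so the C8–O bond would have to be broken and remade from the other side. A8 also lacks the C1 methyl (conjugate addition needed), carries a sulfone to be removed and a C6=C7 alkene to be reduced, and needs a face-selective reduction at C9. A6 requires a multistep synthesis.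
- Comparison: in oxidation level A8 is ahead of 3, which needs three further steps to oxidise C8 and C9. The chosen plan sets against it that all carbons are in place after step 2 and that the directed epoxidation gives the C8 configuration the bridge cannot.

Key step: step 2

## Route

Assumptions and conventions:
- (2Z,6E)-Farnesol 1 is taken as bought as the single 2Z,6E isomer; if only isomer mixtures are on offer, it is separated on AgNO3-impregnated silica gel.
- Daucane numbering is used for the open-chain compounds as well (daucane C10, C9, C8, C7, C6, C5, C1, C2, C3, C4, C11 are farnesane C1 to C11). Descriptors refer to this numbering.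
- The carbocations of step 2 are ion pairs inside the catalyst; they are described in the text and carry no numbers.

Step 1
Reactants: 1 (2Z,6E)-farnesol
Product: 2 (2Z,6E)-farnesyl acetate
Conditions: Ac2O, pyridine, DMAP (cat.), CH2Cl2, 0 °C
Reagents that add atoms: acetic anhydride, CC(=O)OC(C)=O
Why: DMAP-catalysed O-acetylation of a primary allylic alcohol under basic conditions; no stereocentre is formed and the 2Z and 6E geometries are untouched because no allyl cation can arise.

Step 2
Reactants: 2 (2Z,6E)-farnesyl acetate
Product: 3 (1R,4R,5S)-dauc-8-en-5-ol (cis-fused; C1 methyl, C4 isopropyl and C5 hydroxyl on one face)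
Conditions: chiral confined imidodiphosphorimidate Brønsted acid (BINOL-derived, N-triflyl; 10 mol %), H2O (1.5 equiv), CHCl3, 0 °C
Reagents that add atoms: water, O
Why: Proposed new method: the confined acid protonates the acetate and ionises C10–O to the cisoid allyl cation C10–C9–C8, held as an ion pair with the chiral imidodiphosphorimidate anion; the closest known reaction type is the tail-to-head cyclisation of farnesyl and neryl derivatives by terpene synthases and by confined Brønsted acids (resorcinarene capsule, imidodiphosphorimidates), which has not been shown to deliver a daucane. The seven-membered ring closes when C10 bonds to C1, the disubstituted end of the central alkene, formally a 7-endo-trig cation–olefin closure that may also run as 6-exo closure at C5 followed by 1,2-shift of C10 from C5 to C1; the charge appearing at C5 is taken up by C4 of the terminal alkene in a 5-exo-trig closure, so that C5 need not exist as a free secondary cation. Since C10 and C4 add to opposite faces of the (6E) alkene, the C1 methyl and the C5 hydrogen come out trans in the bicyclic C11 cation. A suprafacial 1,2-hydride shift from C4 to C11 creates the isopropyl group, and a second one from C5 to C4 places hydrogen on C4 trans to the C1 methyl, which sets C4 (isopropyl cis to methyl) and returns the charge to the tertiary ring-fusion carbon C5. Water held in the cavity adds to C5 anti to the hydride that has just left, on the face of methyl and isopropyl, which sets C5, makes the fusion cis and releases the proton for the next turnover. C1 is thus controlled by the catalyst, which must pick one enantiotopic fold of the achiral chain, C4 by the alkene geometry relayed through the stereospecific shifts, and C5 by the anti course of shift and capture. The step needs selectivity for seven- over six-membered termination, for closure onto the central alkene over the distant terminal one, and for hydration over elimination; the substrate supplies the 2Z geometry that lets C10 reach C1, the 6E geometry and the 1,5-diene spacing, and the confinement has to supply the rest.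

Step 3
Reactants: 3 (1R,4R,5S)-dauc-8-en-5-ol
Product: 4 (1R,4R,5S,8S,9R)-8,9-epoxydaucan-5-ol (epoxide oxygen on the face of the C5 hydroxyl)
Conditions: VO(acac)2 (5 mol %), t-BuOOH (1.5 equiv), CH2Cl2, 0 °C to rt
Reagents that add atoms: tert-butyl hydroperoxide, CC(C)(C)OO
Why: Hydroxyl-directed epoxidation: the C5 alkoxide and the peroxide bind to pentavalent vanadium, and in a boat-like cycloheptene conformer the oxygen is handed across the ring to the face of C8=C9 on which the C5 oxygen stands, setting C8 and C9 together. The syn epoxide is safe from the C5 hydroxyl, which cannot reach the rear of either epoxide carbon.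

Step 4
Reactants: 4 (1R,4R,5S,8S,9R)-8,9-epoxydaucan-5-ol
Product: 5 (1R,4R,5S,8R,9R)-daucane-5,8,9-triol
Conditions: HClO4 (5 mol %), THF/H2O (1:1), 0 °C
Reagents that add atoms: water, O
Why: Acid-catalysed epoxide hydrolysis of borderline SN2 character: the protonated oxirane opens at the tertiary carbon C8 and water enters anti to the leaving oxygen, so C8 is inverted (hydroxyl opposite to the C5 hydroxyl, methyl on its face) while C9 keeps its oxygen and configuration, giving the trans-diol. High water content and low temperature keep the opening concerted and away from a free C8 cation.

Step 5
Reactants: 5 (1R,4R,5S,8R,9R)-daucane-5,8,9-triol; 6 4-methoxybenzoyl chloride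
Product: 7 (1R,4R,5S,8R,9R)-5,8-dihydroxydaucan-9-yl 4-methoxybenzoate
Conditions: pyridine, DMAP (cat.), CH2Cl2, 0 °C to rt
Reagents that add atoms: none
Why: DMAP-catalysed acyl transfer through the N-acylpyridinium ion: the C9 hydroxyl is the only secondary one, the tertiary hydroxyls at C5 and C8 do not acylate under these conditions, and no stereocentre is touched.

## Compound list

1 | (2Z,6E)-farnesol, (2Z,6E)-3,7,11-trimethyldodeca-2,6,10-trien-1-ol | CC(C)=CCC/C(C)=C/CC/C(C)=C\CO | starting material
2 | (2Z,6E)-farnesyl acetate | CC(C)=CCC/C(C)=C/CC/C(C)=C\COC(C)=O | intermediate
3 | (1R,4R,5S)-dauc-8-en-5-ol, (3R,3aS,8aR)-6,8a-dimethyl-3-(propan-2-yl)-2,3,4,5,8,8a-hexahydro-1H-azulen-3a-ol | CC1=CC[C@@]2(C)CC[C@H](C(C)C)[C@@]2(O)CC1 | intermediate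
4 | (1R,4R,5S,8S,9R)-8,9-epoxydaucan-5-ol, epoxide oxygen syn to the C5 hydroxyl | O1[C@@H]2C[C@@]3(C)CC[C@H](C(C)C)[C@@]3(O)CC[C@]12C | intermediate
5 | (1R,4R,5S,8R,9R)-daucane-5,8,9-triol | O[C@@H]1C[C@@]2(C)CC[C@H](C(C)C)[C@@]2(O)CC[C@@]1(C)O | intermediate
6 | 4-methoxybenzoyl chloride | COc1ccc(cc1)C(Cl)=O | starting material
7 | (1R,4R,5S,8R,9R)-5,8-dihydroxydaucan-9-yl 4-methoxybenzoate | COc1ccc(C(=O)O[C@@H]2C[C@@]3(C)CC[C@H](C(C)C)[C@@]3(O)CC[C@@]2(C)O)cc1 | target

## Step count and risks

Total step count: 5. Longest linear sequence: 5 steps (1 → 2 → 3 → 4 → 5 → 7); 6 enters in step 5.

**Step 2 (key step, proposed new method).**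
- What may go wrong: the cascade may end early, by capture of a nucleophile or loss of a proton after six-membered closure at C5, or at C11 or C4 before the charge has reached C5. Hydration at C5 may take the less hindered face or give way to elimination. The tertiary alcohol may re-ionise and dehydrate. The fold of the achiral chain may be selected poorly.
- Why: closure at C1 runs against the Markovnikov preference and depends on assistance by the terminal alkene; the face of C5 to be hydrated is flanked by methyl and isopropyl; an acid that ionises 2 can also ionise 3.
- Fallback (known chemistry; sets out from 1, comes back at 3; seven operations): the two ring bonds are made one after the other by pericyclic reactions.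
  - Sharpless asymmetric epoxidation of 1 (Ti(OiPr)4, D-(−)-diethyl tartrate, t-BuOOH, CH2Cl2, −20 °C) should give (2R,3S)-2,3-epoxy-(6E)-farnesol F1.
  - I2, PPh3 and imidazole convert it into the epoxy iodide F2, and zinc in ethanol opens this reductively to (3S,6E)-nerolidol F3, in which C8 is a carbinol stereocentre bearing a vinyl group (C9=C10).
  - NBS in CH2Cl2 brings about anti bromoetherification of the central alkene (oxygen to C5, bromine to C1) and gives the bromo tetrahydrofuran F4.
  - Heating in 2,4,6-collidine removes HBr anti to give the exocyclic (E)-enol ether F5, which undergoes Claisen rearrangement in the same flask. C1–C10 forms, the ring oxygen becomes the C5 carbonyl, the C8=C9 alkene appears and the configuration of C8 is passed to C1, giving (R)-cycloheptenone F6.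
  - Me2AlCl (CH2Cl2, −78 to 0 °C) promotes an intramolecular carbonyl-ene reaction between the C5 ketone and the terminal alkene. It forms C4–C5, and its cyclic transition state places the hydroxyl cis to the new isopropenyl group in the cis-fused dienol F7.
  - H2 with RhCl(PPh3)3 in benzene saturates only the 1,1-disubstituted alkene and gives 3.

**Step 3.**
- What may go wrong: weak direction and hence poor facial selectivity.
- Why: the tertiary C5 hydroxyl is three bonds from either alkene carbon and binds vanadium reluctantly; oxygen delivered to the other face leaves an epoxide that the C5 hydroxyl can open across the ring.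
- Fallback (sets out from 3, comes back at 4; no new compound): reagent control in place of substrate direction. Shi epoxidation with the fructose-derived chiral ketone, KHSO5 (as 2KHSO5·KHSO4·K2SO4) and K2CO3 buffer in MeCN/dimethoxymethane/H2O at 0 °C, using the enantiomer of the ketone that attacks the face of the C5 hydroxyl.

**Step 4.**
- What may go wrong: loss of stereochemical integrity at C8 through ionisation, followed by front-side capture by the C5 hydroxyl, hydride shift from C9, or proton loss; partial attack of water at C9.
- Why: C8 is tertiary and the C5 hydroxyl is held close to it on the same face.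
- Fallback (sets out from 3, comes back at 5): SN2 opening at the secondary carbon of the opposite epoxide, with the C5 oxygen masked.
  - Et3SiOTf and 2,6-lutidine give the silyl ether F8.
  - mCPBA (NaHCO3, CH2Cl2) should attack the face away from the silyloxy group and give the anti epoxide F9.
  - KOH in DMSO/H2O with heating opens it at C9 with inversion to the silyl-protected trans-diol F10.
  - Bu4NF in THF frees the C5 hydroxyl and gives 5.

## Further compounds

F1 | step 2 | (2R,3S)-2,3-epoxy-(6E)-farnesol, [(2R,3S)-3-methyl-3-[(3E)-4,8-dimethylnona-3,7-dien-1-yl]oxiran-2-yl]methanol | OC[C@H]1O[C@@]1(C)CC/C=C(\C)CCC=C(C)C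
F2 | step 2 | (2S,3S)-2-(iodomethyl)-3-methyl-3-[(3E)-4,8-dimethylnona-3,7-dien-1-yl]oxirane | IC[C@H]1O[C@@]1(C)CC/C=C(\C)CCC=C(C)C
F3 | step 2 | (3S,6E)-nerolidol, (3S,6E)-3,7,11-trimethyldodeca-1,6,10-trien-3-ol | C=C[C@@](C)(O)CC/C=C(\C)CCC=C(C)C
F4 | step 2 | (5S)-2-(2-bromo-6-methylhept-5-en-2-yl)-5-ethenyl-5-methyloxolane, both C2 epimers, oxygen and bromine added anti across the former alkene | C=C[C@]1(C)CCC(O1)C(C)(Br)CCC=C(C)C
F5 | step 2 | (5S)-5-ethenyl-5-methyl-2-[(2E)-6-methylhept-5-en-2-ylidene]oxolane | C=C[C@]1(C)CC/C(O1)=C(/C)CCC=C(C)C
F6 | step 2 | (2R)-2,5-dimethyl-2-(4-methylpent-3-en-1-yl)cyclohept-4-en-1-one | CC1=CC[C@@](C)(CCC=C(C)C)C(=O)CC1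
F7 | step 2 | (1R,4R,5S)-dauca-8,11(12)-dien-5-ol | CC1=CC[C@@]2(C)CC[C@H](C(C)=C)[C@@]2(O)CC1
F0 | step 3 | none | none
F8 | step 4 | (1R,4R,5S)-5-(triethylsilyloxy)dauc-8-ene | CC1=CC[C@@]2(C)CC[C@H](C(C)C)[C@@]2(O[Si](CC)(CC)CC)CC1
F9 | step 4 | (1R,4R,5S,8R,9S)-8,9-epoxy-5-(triethylsilyloxy)daucane, epoxide oxygen anti to the C5 oxygen | O1[C@H]2C[C@@]3(C)CC[C@H](C(C)C)[C@@]3(O[Si](CC)(CC)CC)CC[C@@]12C
F10 | step 4 | (1R,4R,5S,8R,9R)-5-(triethylsilyloxy)daucane-8,9-diol | O[C@@H]1C[C@@]2(C)CC[C@H](C(C)C)[C@@]2(O[Si](CC)(CC)CC)CC[C@@]1(C)O
A1 | alternative 1 | (S)-citronellol | OCC[C@@H](C)CCC=C(C)C
A2 | alternative 1 | (6S)-8-(tert-butyldimethylsilyloxy)-2,6-dimethyloctan-3-one | CC(C)C(=O)CC[C@H](C)CCO[Si](C)(C)C(C)(C)C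
A3 | alternative 1 | (3R)-3-[2-(tert-butyldimethylsilyloxy)ethyl]-3-methyl-1-(propan-2-yl)cyclopentene | CC(C)C1=C[C@@](C)(CCO[Si](C)(C)C(C)(C)C)CC1
A4 | alternative 2 | 1-[3-(tert-butyldimethylsilyloxymethyl)-2-methyloxiran-2-yl]-4-methylcyclohex-3-en-1-ol, oxirane configured as in the SMILES, either carbinol epimer | CC1=CCC(O)(CC1)[C@]1(C)O[C@@H]1CO[Si](C)(C)C(C)(C)C
A5 | alternative 2 | 2-[2-(tert-butyldimethylsilyloxy)-1-hydroxyethyl]-2,5-dimethylcyclohept-4-en-1-one, configured as in the SMILES | CC1=CC[C@@](C)([C@H](O)CO[Si](C)(C)C(C)(C)C)C(=O)CC1
A6 | alternative 3 | (7R)-2-methyl-7-(propan-2-yl)-6,7-dihydro-5H-cyclopenta[b]pyran-1-ium-3-olate (oxidopyrylium ylide) | Cc1[o+]c2[C@@H](C(C)C)CCc2cc1[O-]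
A7 | alternative 3 | ethynyl 4-methylphenyl sulfone | C#CS(=O)(=O)c1ccc(C)cc1
A8 | alternative 3 | 5,8-oxygen-bridged dauca-1(10),6-dien-9-one with a 4-methylphenylsulfonyl group on C6 | O=C1C=C2CC[C@H](C(C)C)[C@]23O[C@@]1(C)C=C3S(=O)(=O)c1ccc(C)cc1
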